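**Assumptions.** The target has no stereocentres and no E/Z-defined alkenes, so there is no stereochemistry to set. 3,3-Dimethylpent-4-en-2-one (5) is taken as purchasable. The two biaryl couplings (steps 4 and 9) are proposed reactions without direct precedent for these substrates; nothing in this route has been run.

## Retrosynthetic overview

1. Last bond: indole B C3–aryl, formed ortho to the one oxygen that stays a free OH. The phenoxide of the indole A–aryl fragment (from 8) couples with the indol-3-yl radical of 14 (photo-SRN1).
2. 8 comes from O-methylation of 7. 7 comes from the same radical arylation of mono-silylated 2,5-dimethoxyhydroquinone 3 with indole A (6). The TIPS group marks the oxygen that ends as OH.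
3. The central ring is never built: p-benzoquinone → 2,5-dimethoxybenzoquinone (2) → reduction and mono-silylation (3).
4. Indole A ring: photo-SRN1 annulation of 2-iodoaniline with ketone 5. Indole B ring: Bartoli reaction on the nitroarene from 2-bromoaniline, then linear prenylation.
5. Ring order: pyrrole ring of indole A (step 3) and of indole B (step 7) are made separately; the biaryl bonds follow in steps 4 and 9.

## Route

**Step 1**
Reactants: 1, p-benzoquinone
Product: 2, 2,5-dimethoxy-1,4-benzoquinone
Conditions: MeOH, anhydrous ZnCl2, reflux (3 equiv of 1; 2 equiv act as oxidant); product crystallises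
Reagents that add atoms: methanol, CO
Why: Thiele-type oxidative conjugate addition: ZnCl2-activated quinone adds MeOH, excess quinone re-oxidises the methoxyhydroquinone, and the second MeOH adds para to the first.

**Step 2**
Reactants: 2
Product: 3, 2,5-dimethoxy-4-[(triisopropylsilyl)oxy]phenol
Conditions: Na2S2O4, EtOAc/H2O, rt; then crude hydroquinone (3 equiv), TIPSCl (1 equiv), imidazole, DMF, 0 °C, Ar (telescoped; excess diol recovered)
Reagents that add atoms: TIPSCl, CC(C)[Si](Cl)(C(C)C)C(C)C
Why: Dithionite reduction, then statistical mono-silylation of a C2-symmetric diol (either OH gives the same product); the silyl ether marks the oxygen that must end as the free phenol.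

**Step 3**
Reactants: 4, 2-iodoaniline; 5, 3,3-dimethylpent-4-en-2-one
Product: 6, 2-(2-methylbut-3-en-2-yl)-1H-indole
Conditions: 5 (3 equiv), KOtBu (4 equiv), DMSO, hν (350 nm), rt, Ar; aq NH4Cl
Reagents that add atoms: none
Why: Photostimulated SRN1 indole annulation (as for pinacolone → 2-tert-butylindole): the 2-aminophenyl radical couples with the only possible enolate (the other α-carbon is quaternary), and the α-aryl ketone cyclodehydrates onto NH2.

**Step 4**
Reactants: 6; 3
Product: 7, 3,6-dimethoxy-2-[2-(2-methylbut-3-en-2-yl)-1H-indol-3-yl]-4-[(triisopropylsilyl)oxy]phenol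
Conditions: 6, NIS (0.98 equiv), DMF, 0 °C, dark; add to 3 (4 equiv) + KOtBu (4 equiv) in degassed DMSO; 390 nm LEDs, rt; aq NH4Cl (excess 3 recovered)
Reagents that add atoms: none (iodine from NIS, O=C1CCC(=O)N1I, is put on C3 and expelled in the same pot)
Why: Proposed new method: the 3-iodoindole formed in situ accepts an electron from the photoexcited phenoxide and loses iodide to give the indol-3-yl σ-radical, which couples at the only free carbon ortho to O−; the dienone radical anion passes its electron to the next iodoindole (SRN1 chain) and tautomerises to the phenol. Closest known reaction: photostimulated SRN1 ortho-arylation of 4-alkoxyphenoxides with (hetero)aryl halides. Stoichiometric phenoxide, with no free alkoxide, keeps the TIPS ether intact.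

**Step 5**
Reactants: 7
Product: 8, 3-{2,3,6-trimethoxy-5-[(triisopropylsilyl)oxy]phenyl}-2-(2-methylbut-3-en-2-yl)-1H-indole
Conditions: MeI, K2CO3, acetone, 50 °C (sealed)
Reagents that add atoms: iodomethane, CI
Why: Williamson O-methylation of the only free phenol; K2CO3 is too weak to deprotonate the indole N–H and does not cleave the aryl TIPS ether.

**Step 6**
Reactants: 9, 2-bromoaniline
Product: 10, 1-bromo-2-nitrobenzene
Conditions: mCPBA (4 equiv), 1,2-dichloroethane, 80 °C
Reagents that add atoms: mCPBA, OOC(=O)c1cccc(Cl)c1
Why: Peracid oxidation of an electron-poor aniline through the hydroxylamine and nitroso stages to the nitroarene.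

**Step 7**
Reactants: 10; 11, vinylmagnesium bromide
Product: 12, 7-bromo-1H-indole
Conditions: 11 (3.2 equiv), THF, −45 °C; aq NH4Cl
Reagents that add atoms: none beyond reactant 11
Why: Bartoli indole synthesis; the ortho bromine drives the [3,3]-shift of the N-aryl-O-vinylhydroxylamine intermediate and ends at C7.

**Step 8**
Reactants: 12; 13, 1-bromo-3-methylbut-2-ene (prenyl bromide)
Product: 14, 7-(3-methylbut-2-en-1-yl)-1H-indole
Conditions: 13, Zn, LiCl, THF → prenylZnBr·LiCl (2.5 equiv); Pd(OAc)2 (2 mol %), CPhos (4 mol %), THF, rt
Reagents that add atoms: none beyond reactant 13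
Why: Linear-selective Negishi coupling of a prenylzinc halide; the bulky biarylphosphine favours reductive elimination at the unsubstituted allyl terminus, and the extra zinc reagent covers the N–H.

**Step 9**
Reactants: 8; 14
Product: 15, asterriquinol H
Conditions: 14 (1.5 equiv), NIS (1.45 equiv), DMF, 0 °C, dark; add to 8, CsF, Cs2CO3 in degassed DMSO (aryl–OTIPS cleaved in situ); 390 nm LEDs, rt; aq NH4Cl
Reagents that add atoms: none
Why: Proposed new method: the same phenoxide photo-SRN1 arylation as step 4; fluoride unmasks the phenoxide, whose single free ortho C–H (the other ortho and the para position carry OMe) takes the 7-prenylindol-3-yl radical, so the new bond forms next to the OH that remains free. Closest known reaction as in step 4; carbonate rather than alkoxide avoids base-induced prenyl isomerisation and keeps both indole N–H groups protonated.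

## Compound list

1 | p-benzoquinone | O=C1C=CC(=O)C=C1 | starting material
2 | 2,5-dimethoxy-1,4-benzoquinone | COC1=CC(=O)C(OC)=CC1=O | intermediate
3 | 2,5-dimethoxy-4-[(triisopropylsilyl)oxy]phenol | COc1cc(O[Si](C(C)C)(C(C)C)C(C)C)c(OC)cc1O | intermediate
4 | 2-iodoaniline | Nc1ccccc1I | starting material
5 | 3,3-dimethylpent-4-en-2-one | CC(=O)C(C)(C)C=C | starting material
6 | 2-(2-methylbut-3-en-2-yl)-1H-indole | C=CC(C)(C)c1cc2ccccc2[nH]1 | intermediate
7 | 3,6-dimethoxy-2-[2-(2-methylbut-3-en-2-yl)-1H-indol-3-yl]-4-[(triisopropylsilyl)oxy]phenol | C=CC(C)(C)c1[nH]c2ccccc2c1-c1c(O)c(OC)cc(O[Si](C(C)C)(C(C)C)C(C)C)c1OC | intermediate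
8 | 3-{2,3,6-trimethoxy-5-[(triisopropylsilyl)oxy]phenyl}-2-(2-methylbut-3-en-2-yl)-1H-indole | C=CC(C)(C)c1[nH]c2ccccc2c1-c1c(OC)c(OC)cc(O[Si](C(C)C)(C(C)C)C(C)C)c1OC | intermediate
9 | 2-bromoaniline | Nc1ccccc1Br | starting material
10 | 1-bromo-2-nitrobenzene | O=[N+]([O-])c1ccccc1Br | intermediate
11 | vinylmagnesium bromide | C=C[Mg]Br | starting material
12 | 7-bromo-1H-indole | Brc1cccc2cc[nH]c12 | intermediate
13 | 1-bromo-3-methylbut-2-ene | CC(C)=CCBr | starting material
14 | 7-(3-methylbut-2-en-1-yl)-1H-indole | CC(C)=CCc1cccc2cc[nH]c12 | intermediate
15 | asterriquinol H, 2,4,5-trimethoxy-3-[2-(2-methylbut-3-en-2-yl)-1H-indol-3-yl]-6-[7-(3-methylbut-2-en-1-yl)-1H-indol-3-yl]phenol | C=CC(C)(C)c1[nH]c2ccccc2c1-c1c(OC)c(O)c(-c2c[nH]c3c(CC=C(C)C)cccc23)c(OC)c1OC | target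

## Totals and risks

Total steps: 9. Longest linear sequence: 5 (steps 1 → 2 → 4 → 5 → 9). Step 3 feeds step 4; steps 6–8 feed step 9.

Steps most likely to fail:

1. **Step 9** (final phenoxide/indolyl-radical coupling with an N–H iodoindole; competing reduction of the radical by solvent or indole self-coupling). Fallback: polar umpolung. Desilylate 8, oxidise the p-methoxyphenol with PhI(OAc)2 in MeOH to the quinone monoketal, then add 14 by acid-promoted SN2′ arylation in HFIP, which also puts the indole ortho to the regenerated OH.
2. **Step 4** (hindered 2-tert-alkylindol-3-yl radical; TIPS ether must survive). Fallback: attach indole A at the quinone oxidation level. Acid-promoted conjugate addition of 6 to 2,5-dibromo-1,4-benzoquinone (from hydroquinone) and re-oxidation, NaOMe displacement of both bromides, dithionite reduction, selective TIPS protection of the unhindered OH, then methylation to reach 8.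
3. **Step 8** (linear versus branched selectivity and the free N–H in the Negishi coupling). Fallback: build the indole after prenylation. Couple prenylzinc with 10 to give 1-nitro-2-prenylbenzene, then run the Bartoli reaction on that nitroarene to reach 14.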